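Thursday's run is the very flask asked about, followed up to 15.0 min, so its readings are what you have to go on.

| flask | substrate | reagent | catalyst | added ligand | remark |
|---|---|---|---|---|---|
| Thursday's | 13 mM | 1 equiv | 0.66 mol% | 0.10 mM | the very flask that is asked about, followed so far |
| flask | 13 mM | 1.00 equiv | 0.66 mol% | 0.10 mM |  |

Thursday's run (percent of the substrate charged)

| time / min | product / % | substrate / % |
|---|---|---|
| 1.33 | 3.5 | 96.6 |
| 4.00 | 9.6 | 90.1 |
| 8.00 | 15.7 | 83.1 |
| 12.0 | 22.4 | 77.5 |
| 15.0 | 26.3 | 73.2 |

(readings scatter by 0.5 percentage points)

* apparent order in catalyst when 5.0% of the substrate are converted (percent change of the rate of making product for one percent more catalyst charged)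
* apparent order in reagent when 5.0% of the substrate are converted (percent change of the rate of making product for one percent more reagent charged)

- no earlier run changes the charge of catalyst; that part of a forecast is a guess
- no earlier run changes the charge of reagent; that part of a forecast is a guess

At the first reading, 1.33 min, you find 3.5% product beside 96.6% substrate, and the two add up to about the charge at each later reading, so little stands between them. Taking one reagent per substrate, you can write the balance of the reagent, which at 1.00 equiv shares the part of limiting reagent with the substrate:

[reagent] = 13 mM × (equivalents charged − fraction converted)

Through the middle and up to 15.0 min both partners shrink together. Between the first and the last interval the rate falls to 0.494 of its first value, while the substrate falls to 0.758 of its first reading, whose square is 0.575. With equal charges the two partners stay equal, so you read a total order of about two, within the scatter, and these readings do not split it between them; first order in each is your assumption, since no run changes the reagent. On that assumption the balance says what one percent more reagent does, through the lever of the charge, meaning the charge divided by what is left of it: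

lever = 1.05 at 5.0% converted

Your own reckoning for the order in reagent, resting on that assumption, is this lever, and it grows as the flask runs, to 1.36 at 15.0 min. For the catalyst you have no reckoning, because no run changes it, though its 0.0858 mM stands close to 0.10 mM of added ligand.

The forecast says 0.9 for catalyst and 0.7 for reagent, with the reagent shaded because, in its words, “one run cannot separate this from product inhibition or slow catalyst loss”. The lever stands above its number for the reagent.

The flask gives 1.5 for catalyst and 1.1 for reagent.

    catalyst + added ligand ⇌ idle complex, settled at all times (K = 32000 M⁻¹)
    substrate + reagent + catalyst ⇌ catalyst + product (K = 210 M⁻¹, k = 59400 M⁻² min⁻¹)

The lever of 1.05 stands beside the 1.1 for reagent, and the catalyst order is the one that runs well above a plain first order. In this flask 60.6% of the catalyst charged sits as idle complex, an off-cycle form, at 4.00 min. Extra catalyst therefore uses up added ligand as well and works at a larger free share, because of that joining. In the simulated run without that joining, the order in catalyst drops from 1.5 to 1.0.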